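The constants used here were drawn at random within sensible limits; the run is a simulation.

You charge 0.097 M of X and hold D over the flask, and at the end you want the amounts of X, G and G.Q.

- Friday's: X 0.097 M; D 6.8 mM (held); time 20 h
- Tuesday's: X 0.097 M; D 6.8 mM (held); time 12 h

    X → G (k1 = 1.6 × 10⁻⁴ s⁻¹)
    E → Q (k2 = 9.2 × 10⁻⁵ s⁻¹)
    G + Q → G.Q (k3 = 0.014 L mol⁻¹ s⁻¹)
    2 Q → J (k4 = 0.0057 L mol⁻¹ s⁻¹)
    Q → Z (k5 = 0.0036 s⁻¹)
    D ⇌ E, rate k6*(csat - [E]) (k6 = 0.092 s⁻¹, csat = 6.8 mM)

- for a step with 2 of a species take k times the square, and two of it per event
- at the start none of E is dissolved
- run time (Friday's): 20 h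

- which of these there is most of at the end, counted by the X in it, Friday's (G.Q / X / G)
- which of these there is most of at the end, counted by the X in it, Tuesday's (G.Q / X / G)
- how much there is at the end of the one of these that leads, in percent of the X charged: Friday's
- how much there is at the end of the one of these that leads, in percent of the X charged: Tuesday's

Count turnovers first. One lifetime of X is 1.74 h, so Friday's run lasts 11.5 lifetimes and Tuesday's 6.91. What remains to reckon is what G loses.

E starts at none but comes up near 6.8 mM because transfer is faster than its use, so Q is supplied at 2.25 mM h⁻¹. Each Q is then caught by G or goes to Z, while the step to J is far slower per Q. Call the capture share the part of Q that G catches at full charge, a branching ratio: 27.4%.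

For the high extreme, X becomes G at once and G holds its full charge. G.Q then reaches 12.7% on Friday's and 7.63% on Tuesday's.

For the low extreme, capture starts one lifetime late, and G stands throughout at what the high extreme leaves at its end. This gives 10.5% and 6.16%. The real flask starts with no G and its G falls as G.Q forms, so I place it between them.

Taking the midpoints, I expect G to lead on Friday's at 88.4%, and G on Tuesday's at 93.1%.

The forecast names G at 88.8% on Friday's and G at 93.4% on Tuesday's, above my figures, saying: “Roughly three quarters of that Q is lost to Z rather than captured by G”.

The simulation gives G at 88.7% on Friday's and G at 93.4% on Tuesday's.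

Now read Friday's flask at 3.0 d. The capture share at full charge puts G.Q at 45.8%, and the late start with G already down puts it at 27.7%. That flask holds 37.8% of G.Q, less than the first figure and more than the second, and 62.2% of G.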